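**Retrosynthetic overview**
1. The furanone ring is cut into two pieces: O1–C2(=O)–C3(CH3) is a propanoic acid unit, and C4–C5 are the ester carbon and the α-carbon of an α-bromoacrylate. Both ring bonds between the pieces (O1–C5 and C3–C4) are made in one flask by copper-mediated vinylic C–O coupling followed by Dieckmann closure.
2. Enabling feature: in the 4-hydroxy-3-methylfuran-2(5H)-one ring, the acyl-level carbon C4 sits next to the sp2 carbon C5, which carries the ring oxygen and the exocyclic C=C. C5 can therefore be a vinyl bromide whose geometry (side chain cis to C4) is copied into the E ylidene.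
3. The (E)-α-bromoacrylate comes from the chain aldehyde by a bromo Still–Gennari olefination. The aldehyde comes from a B-alkyl Suzuki–Miyaura coupling of benzyl (S)-2-methylpent-4-enoate (Evans allylation sets the S centre) with a 2-bromo-1-alkene.
4. The bromoalkene fragment is built by ester alkylation with 2,3-dibromopropene, an Eschenmoser–Claisen rearrangement (E trisubstituted alkene) and addition of 3-furyllithium (furyl ketone, masked as a dioxolane).
5. Ring order: furan (bought), dioxolane (temporary, step 6), furanone (step 14, the only ring built for the target), dioxolane removed in step 15.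

Key step: step 14

Remark: the target SMILES fixes the ylidene as E (side chain anti to the ring oxygen) and the methyl-bearing carbon as S; the tetronic acid is drawn and named as its 4-hydroxy enol tautomer.

**Route**

Step 1
Reactants: 1 ethyl acetate; 2 2,3-dibromopropene
Product: 3 ethyl 4-bromopent-4-enoate
Conditions: LiN(i-Pr)2, THF, −78 °C; then 2, DMPU, −78 → −20 °C
Reagents that add atoms: none
Why: Ester enolate alkylation (SN2 at the allylic CH2Br of 2, the vinylic C–Br bond being inert), run cold to outpace Claisen self-condensation.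

Step 2
Reactants: 3 ethyl 4-bromopent-4-enoate
Product: 4 4-bromopent-4-enal
Conditions: i-Bu2AlH (1.05 equiv), CH2Cl2, −78 °C; MeOH, then aq. potassium sodium tartrate
Reagents that add atoms: none
Why: Partial ester reduction with i-Bu2AlH at −78 °C should stop at the aluminium hemiacetal, which releases the aldehyde on work-up.

Step 3
Reactants: 4 4-bromopent-4-enal
Product: 5 6-bromo-2-methylhepta-1,6-dien-3-ol (racemic)
Conditions: CH2=C(CH3)MgBr, THF, −78 → 0 °C; aq. NH4Cl
Reagents that add atoms: isopropenylmagnesium bromide CC(=C)[Mg]Br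
Why: Grignard 1,2-addition to the aldehyde; the carbinol centre is left racemic because it is destroyed in step 4.

Step 4
Reactants: 5 6-bromo-2-methylhepta-1,6-dien-3-ol
Product: 7 (4E)-8-bromo-N,N,4-trimethylnona-4,8-dienamide, via ketene aminal 6 (not isolated)
Conditions: CH3C(OMe)2NMe2 (3 equiv), xylene, 140 °C, MeOH distilled off
Reagents that add atoms: N,N-dimethylacetamide dimethyl acetal COC(C)(OC)N(C)C
Why: Eschenmoser–Claisen rearrangement, in which the [3,3] shift of 6 through a chair transition state with the bromobutenyl chain equatorial (an axial chain would clash with NMe2) should give the E trisubstituted alkene.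

Step 5
Reactants: 7 (4E)-8-bromo-N,N,4-trimethylnona-4,8-dienamide; 8 3-bromofuran
Product: 10 (4E)-8-bromo-1-(furan-3-yl)-4-methylnona-4,8-dien-1-one, via 3-furyllithium 9 (not isolated)
Conditions: 8, n-BuLi, THF, −78 °C; then 7, −78 °C; aq. NH4Cl
Reagents that add atoms: none
Why: Bromine–lithium exchange followed by aryllithium addition to the tertiary amide gives a tetrahedral lithium hemiaminal that is stable at −78 °C and releases the ketone only on work-up (ketone synthesis from N,N-dimethylamides), and at this temperature 9 neither isomerises nor exchanges with the vinyl bromide.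

Step 6
Reactants: 10 (4E)-8-bromo-1-(furan-3-yl)-4-methylnona-4,8-dien-1-one
Product: 11 2-[(3E)-7-bromo-3-methylocta-3,7-dien-1-yl]-2-(furan-3-yl)-1,3-dioxolane
Conditions: Me3SiOCH2CH2OSiMe3, Me3SiOTf (cat.), CH2Cl2, −78 → −20 °C; then pyridine
Reagents that add atoms: 1,2-bis(trimethylsilyloxy)ethane C[Si](C)(C)OCCO[Si](C)(C)C
Why: Noyori ketalisation, driven by formation of hexamethyldisiloxane under aprotic cold conditions that spare the furan and both alkenes, masks the enolisable ketone against the bases of steps 13 and 14.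

Step 7
Reactants: 12 (4R)-4-benzyl-3-propanoyl-1,3-oxazolidin-2-one; 13 allyl iodide
Product: 15 (4R)-4-benzyl-3-[(2S)-2-methylpent-4-enoyl]-1,3-oxazolidin-2-one, via sodium Z-enolate 14 (not isolated)
Conditions: NaN(SiMe3)2, THF, −78 °C; then 13, −78 → −45 °C
Reagents that add atoms: none
Why: Evans asymmetric alkylation, in which the chelated Z-enolate 14 is allylated on the face opposite the benzyl group of the R auxiliary, which should set the S methyl stereocentre.

Step 8
Reactants: 15 (4R)-4-benzyl-3-[(2S)-2-methylpent-4-enoyl]-1,3-oxazolidin-2-one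
Product: 16 benzyl (2S)-2-methylpent-4-enoate
Conditions: BnOH, n-BuLi, THF, −78 °C (LiOBn); then 15, −78 → 0 °C
Reagents that add atoms: benzyl alcohol OCc1ccccc1
Why: Evans transesterification, in which LiOBn attacks the exocyclic imide carbonyl and frees the auxiliary without epimerisation, giving a non-volatile ester that tolerates the Suzuki conditions.

Step 9
Reactants: 17 methyl 2-[bis(2,2,2-trifluoroethoxy)phosphoryl]acetate
Product: 18 methyl 2,2-dibromo-2-[bis(2,2,2-trifluoroethoxy)phosphoryl]acetate
Conditions: Br2, NaOH, H2O, 0 °C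
Reagents that add atoms: bromine BrBr
Why: Hypobromite dibromination of the doubly activated methylene (α-halogenation of a phosphonoacetate), the second bromination being faster than the first.

Step 10
Reactants: 18 methyl 2,2-dibromo-2-[bis(2,2,2-trifluoroethoxy)phosphoryl]acetate
Product: 19 methyl 2-bromo-2-[bis(2,2,2-trifluoroethoxy)phosphoryl]acetate (racemic)
Conditions: SnCl2·2H2O, EtOH/H2O, 0 °C
Reagents that add atoms: none
Why: Halophilic monodebromination of the gem-dibromide by divalent tin, which should stop at the monobromide because its remaining bromine is far less electrophilic.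

Step 11
Reactants: 16 benzyl (2S)-2-methylpent-4-enoate; 11 2-[(3E)-7-bromo-3-methylocta-3,7-dien-1-yl]-2-(furan-3-yl)-1,3-dioxolane
Product: 21 benzyl (2S,9E)-12-[2-(furan-3-yl)-1,3-dioxolan-2-yl]-2,10-dimethyl-6-methylidenedodec-9-enoate, via alkylborane 20 (not isolated)
Conditions: 16, 9-BBN, THF, 0 °C → rt; then 11, PdCl2(dppf) (5 mol%), AsPh3, Cs2CO3, DMF/H2O, rt
Reagents that add atoms: none
Why: B-alkyl Suzuki–Miyaura coupling, in which 9-BBN hydroborates only the terminal alkene of 16 (before 11 is added) and the alkylborane couples with the 2-bromoalkene to build the 1,1-disubstituted alkene, while the ester stereocentre is not touched by Cs2CO3 at room temperature.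

Step 12
Reactants: 21 benzyl (2S,9E)-12-[2-(furan-3-yl)-1,3-dioxolan-2-yl]-2,10-dimethyl-6-methylidenedodec-9-enoate
Product: 22 (2S,9E)-12-[2-(furan-3-yl)-1,3-dioxolan-2-yl]-2,10-dimethyl-6-methylidenedodec-9-enal
Conditions: i-Bu2AlH (1.1 equiv), CH2Cl2, −78 °C; MeOH, then aq. potassium sodium tartrate
Reagents that add atoms: none
Why: Partial ester-to-aldehyde reduction with i-Bu2AlH at −78 °C via the tetrahedral aluminium hemiacetal, with a cold non-basic work-up that should leave the α-methyl stereocentre intact.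

Step 13
Reactants: 22 (2S,9E)-12-[2-(furan-3-yl)-1,3-dioxolan-2-yl]-2,10-dimethyl-6-methylidenedodec-9-enal; 19 methyl 2-bromo-2-[bis(2,2,2-trifluoroethoxy)phosphoryl]acetate
Product: 23 methyl (2E,4S,11E)-2-bromo-14-[2-(furan-3-yl)-1,3-dioxolan-2-yl]-4,12-dimethyl-8-methylidenetetradeca-2,11-dienoate
Conditions: 19, KOt-Bu, 18-crown-6, THF, −78 °C; then 22, −78 °C
Reagents that add atoms: none
Why: Still–Gennari-type Horner–Wadsworth–Emmons olefination with an α-bromophosphonate, in which the electron-poor trifluoroethyl phosphonate eliminates from the kinetic adduct and should place the chain cis to the ester and trans to bromine (the E bromoacrylate), the stabilised anion being too weakly basic to epimerise the aldehyde.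

Step 14
Reactants: 23 methyl (2E,4S,11E)-2-bromo-14-[2-(furan-3-yl)-1,3-dioxolan-2-yl]-4,12-dimethyl-8-methylidenetetradeca-2,11-dienoate; 24 caesium propanoate
Product: 26 (5E)-5-[(2S,9E)-12-[2-(furan-3-yl)-1,3-dioxolan-2-yl]-2,10-dimethyl-6-methylidenedodec-9-en-1-ylidene]-4-hydroxy-3-methylfuran-2(5H)-one, via enol propanoate 25 (not isolated)
Conditions: EtCO2Cs (1.3 equiv), CuI (20 mol%), 3,4,7,8-tetramethyl-1,10-phenanthroline (40 mol%), toluene, 90 °C; then THF, LiN(SiMe3)2 (3 equiv), −78 → −20 °C; cold 1 M HCl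
Reagents that add atoms: none
Why: Proposed new method: a formal [3+2] annulation in which propanoate acts as an O,C-bisnucleophile toward the C(Br)–C(=O) unit of 23: phenanthroline-ligated CuO2CEt adds oxidatively into the vinylic C–Br bond and C–O reductive elimination from the trivalent vinylcopper forms the O1–C5 bond with retention to give 25, after which LiN(SiMe3)2 deprotonates the propanoyl CH2, whose carbon attacks the neighbouring methyl ester and expels methoxide to form C3–C4, the acidic tetronate being the thermodynamic sink. The closest known reaction types are the stereoretentive substitution of vinyl halides by copper carboxylates (Ullmann-type enol ester synthesis) and the Dieckmann cyclisation of enol esters of α-keto esters to 5-ylidene tetronic acids, here run in one flask on an α-bromoacrylate. The furanone ring closes by a 5-exo-trig acyl substitution. No stereocentre is formed: the E geometry of the ylidene is fixed by retention at the brominated carbon, and the existing S centre should survive because allylic 1,3-strain holds its C–H bond in the alkene plane, where it cannot be removed as a vinylogous proton. The step needs C–O coupling at the α-carbon instead of conjugate addition, and ring closure instead of intermolecular Claisen chemistry; the first is secured by the copper-bound carboxylate and the hindered β-carbon, the second by the five-membered transition state at −78 °C.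

Step 15
Reactants: 26 (5E)-5-[(2S,9E)-12-[2-(furan-3-yl)-1,3-dioxolan-2-yl]-2,10-dimethyl-6-methylidenedodec-9-en-1-ylidene]-4-hydroxy-3-methylfuran-2(5H)-one
Product: 27 (5E)-5-[(2S,9E)-13-(furan-3-yl)-2,10-dimethyl-6-methylidene-13-oxotridec-9-en-1-ylidene]-4-hydroxy-3-methylfuran-2(5H)-one
Conditions: 1 M HCl, THF, 0 °C → rt, in the dark
Reagents that add atoms: water O
Why: Acid-catalysed hydrolysis of the aryl ketone dioxolane via a furyl-stabilised oxocarbenium ion under conditions mild enough for the 1,1-disubstituted alkene and the E ylidene, with no stereocentre touched.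

**Compound list**
1 | ethyl acetate | CCOC(C)=O | starting material
2 | 2,3-dibromopropene | C=C(Br)CBr | starting material
3 | ethyl 4-bromopent-4-enoate | CCOC(=O)CCC(Br)=C | intermediate
4 | 4-bromopent-4-enal | O=CCCC(Br)=C | intermediate
5 | 6-bromo-2-methylhepta-1,6-dien-3-ol (racemic) | C=C(C)C(O)CCC(Br)=C | intermediate
6 | 1-[(6-bromo-2-methylhepta-1,6-dien-3-yl)oxy]-N,N-dimethylethen-1-amine (ketene aminal) | C=C(N(C)C)OC(CCC(Br)=C)C(C)=C | intermediate (not isolated)
7 | (4E)-8-bromo-N,N,4-trimethylnona-4,8-dienamide | CN(C)C(=O)CC/C(C)=C/CCC(Br)=C | intermediate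
8 | 3-bromofuran | Brc1ccoc1 | starting material
9 | 3-furyllithium | [Li]c1ccoc1 | intermediate (not isolated)
10 | (4E)-8-bromo-1-(furan-3-yl)-4-methylnona-4,8-dien-1-one | O=C(CC/C(C)=C/CCC(Br)=C)c1ccoc1 | intermediate
11 | 2-[(3E)-7-bromo-3-methylocta-3,7-dien-1-yl]-2-(furan-3-yl)-1,3-dioxolane | C=C(Br)CC/C=C(\C)CCC1(OCCO1)c1ccoc1 | intermediate
12 | (4R)-4-benzyl-3-propanoyl-1,3-oxazolidin-2-one | CCC(=O)N1[C@H](Cc2ccccc2)COC1=O | starting material
13 | allyl iodide | C=CCI | starting material
14 | sodium (Z)-enolate of 12 | C/C=C(\[O-])N1[C@H](Cc2ccccc2)COC1=O.[Na+] | intermediate (not isolated)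
15 | (4R)-4-benzyl-3-[(2S)-2-methylpent-4-enoyl]-1,3-oxazolidin-2-one | C=CC[C@H](C)C(=O)N1[C@H](Cc2ccccc2)COC1=O | intermediate
16 | benzyl (2S)-2-methylpent-4-enoate | C=CC[C@H](C)C(=O)OCc1ccccc1 | intermediate
17 | methyl 2-[bis(2,2,2-trifluoroethoxy)phosphoryl]acetate | COC(=O)CP(=O)(OCC(F)(F)F)OCC(F)(F)F | starting material
18 | methyl 2,2-dibromo-2-[bis(2,2,2-trifluoroethoxy)phosphoryl]acetate | COC(=O)C(Br)(Br)P(=O)(OCC(F)(F)F)OCC(F)(F)F | intermediate
19 | methyl 2-bromo-2-[bis(2,2,2-trifluoroethoxy)phosphoryl]acetate (racemic) | COC(=O)C(Br)P(=O)(OCC(F)(F)F)OCC(F)(F)F | intermediate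
20 | benzyl (2S)-5-(9-borabicyclo[3.3.1]nonan-9-yl)-2-methylpentanoate | C1CCC2CCCC1B2CCC[C@H](C)C(=O)OCc1ccccc1 | intermediate (not isolated)
21 | benzyl (2S,9E)-12-[2-(furan-3-yl)-1,3-dioxolan-2-yl]-2,10-dimethyl-6-methylidenedodec-9-enoate | C=C(CC/C=C(\C)CCC1(OCCO1)c1ccoc1)CCC[C@H](C)C(=O)OCc1ccccc1 | intermediate
22 | (2S,9E)-12-[2-(furan-3-yl)-1,3-dioxolan-2-yl]-2,10-dimethyl-6-methylidenedodec-9-enal | C=C(CC/C=C(\C)CCC1(OCCO1)c1ccoc1)CCC[C@H](C)C=O | intermediate
23 | methyl (2E,4S,11E)-2-bromo-14-[2-(furan-3-yl)-1,3-dioxolan-2-yl]-4,12-dimethyl-8-methylidenetetradeca-2,11-dienoate | C=C(CC/C=C(\C)CCC1(OCCO1)c1ccoc1)CCC[C@H](C)/C=C(/Br)C(=O)OC | intermediate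
24 | caesium propanoate | CCC(=O)[O-].[Cs+] | starting material
25 | methyl (2E,4S,11E)-14-[2-(furan-3-yl)-1,3-dioxolan-2-yl]-4,12-dimethyl-8-methylidene-2-(propanoyloxy)tetradeca-2,11-dienoate | C=C(CC/C=C(\C)CCC1(OCCO1)c1ccoc1)CCC[C@H](C)/C=C(/OC(=O)CC)C(=O)OC | intermediate (not isolated)
26 | (5E)-5-[(2S,9E)-12-[2-(furan-3-yl)-1,3-dioxolan-2-yl]-2,10-dimethyl-6-methylidenedodec-9-en-1-ylidene]-4-hydroxy-3-methylfuran-2(5H)-one | C=C(CC/C=C(\C)CCC2(OCCO2)c2ccoc2)CCC[C@H](C)/C=C1/OC(=O)C(C)=C1O | intermediate
27 | (5E)-5-[(2S,9E)-13-(furan-3-yl)-2,10-dimethyl-6-methylidene-13-oxotridec-9-en-1-ylidene]-4-hydroxy-3-methylfuran-2(5H)-one | C=C(CC/C=C(\C)CCC(=O)c1ccoc1)CCC[C@H](C)/C=C1/OC(=O)C(C)=C1O | target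

**Step count and risks**

Total step count: 15. Longest linear sequence: 11 steps (steps 1–6 and 11–15).

Steps most likely to fail:

1. Step 14 (proposed new method). The intermolecular C–O coupling may stall on the hindered α-bromoacrylate, the bromide may lose its geometry through reversible conjugate addition of carboxylate, and the enolate of 25 may fragment to methylketene instead of closing the ring. The fallback sets out from 23 and returns at 26; it makes the C3–C4 bond first and the O1–C5 bond last, using known reactions only. Saponification (LiOH, THF/H2O, 0 °C) should give (2E,4S,11E)-2-bromo-14-[2-(furan-3-yl)-1,3-dioxolan-2-yl]-4,12-dimethyl-8-methylidenetetradeca-2,11-dienoic acid F1. Activation with 1,1'-carbonyldiimidazole in THF gives 1-[(2E,4S,11E)-2-bromo-14-[2-(furan-3-yl)-1,3-dioxolan-2-yl]-4,12-dimethyl-8-methylidenetetradeca-2,11-dienoyl]imidazole F2. This acylates the dilithium dianion of propanoic acid (LiN(i-Pr)2, 2 equiv, THF, −78 °C) on carbon to give (4E,6S,13E)-4-bromo-16-[2-(furan-3-yl)-1,3-dioxolan-2-yl]-2,6,14-trimethyl-10-methylidene-3-oxohexadeca-4,13-dienoic acid F3, which is kept cold as its caesium salt to avoid decarboxylation. The ring is then closed by the known copper-catalysed intramolecular O-vinylation of a carboxylic acid (CuI, trans-N,N'-dimethylcyclohexane-1,2-diamine, Cs2CO3, dioxane, 70 °C), a 5-exo closure with retention that should give 26.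

2. Step 13. The olefination may give insufficient E/Z selectivity, or the α-methyl aldehyde may epimerise under the basic conditions. The fallback sets out from 22 and returns at 26; it fixes the geometry by a syn addition to an alkyne instead of an olefination. Corey–Fuchs dibromo-olefination (CBr4, PPh3, Et3N, CH2Cl2, 0 °C) gives 2-[(3E,11S)-13,13-dibromo-3,11-dimethyl-7-methylidenetrideca-3,12-dien-1-yl]-2-(furan-3-yl)-1,3-dioxolane F4. Treatment with n-BuLi (2.1 equiv, THF, −78 °C) and then ClCO2Me gives methyl (4S,11E)-14-[2-(furan-3-yl)-1,3-dioxolan-2-yl]-4,12-dimethyl-8-methylidenetetradec-11-en-2-ynoate F5. Syn hydrostannation (Bu3SnH, Pd(PPh3)4 cat., THF, rt) places tin on the α-carbon and gives methyl (2E,4S,11E)-14-[2-(furan-3-yl)-1,3-dioxolan-2-yl]-4,12-dimethyl-8-methylidene-2-(tributylstannyl)tetradeca-2,11-dienoate F6. Iododestannylation (I2, CH2Cl2, 0 °C) with retention gives methyl (2E,4S,11E)-14-[2-(furan-3-yl)-1,3-dioxolan-2-yl]-2-iodo-4,12-dimethyl-8-methylidenetetradeca-2,11-dienoate F7, which takes the place of 23 under the conditions of step 14 and should give 26.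

3. Step 12. The reduction may run on to the primary alcohol, and the aldehyde may epimerise during a slow aluminium work-up. The fallback sets out from 21 and returns at 22; it replaces the partial reduction by full reduction and re-oxidation. LiAlH4 (THF, 0 °C) should give (2S,9E)-12-[2-(furan-3-yl)-1,3-dioxolan-2-yl]-2,10-dimethyl-6-methylidenedodec-9-en-1-ol F8, and buffered Dess–Martin oxidation (Dess–Martin periodinane, NaHCO3, CH2Cl2, 0 °C) should return 22 without epimerisation.

**Further compounds**
F1 | step 14 | (2E,4S,11E)-2-bromo-14-[2-(furan-3-yl)-1,3-dioxolan-2-yl]-4,12-dimethyl-8-methylidenetetradeca-2,11-dienoic acid | C=C(CC/C=C(\C)CCC1(OCCO1)c1ccoc1)CCC[C@H](C)/C=C(/Br)C(=O)O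
F2 | step 14 | 1-[(2E,4S,11E)-2-bromo-14-[2-(furan-3-yl)-1,3-dioxolan-2-yl]-4,12-dimethyl-8-methylidenetetradeca-2,11-dienoyl]imidazole | C=C(CC/C=C(\C)CCC1(OCCO1)c1ccoc1)CCC[C@H](C)/C=C(/Br)C(=O)n1ccnc1
F3 | step 14 | (4E,6S,13E)-4-bromo-16-[2-(furan-3-yl)-1,3-dioxolan-2-yl]-2,6,14-trimethyl-10-methylidene-3-oxohexadeca-4,13-dienoic acid | C=C(CC/C=C(\C)CCC1(OCCO1)c1ccoc1)CCC[C@H](C)/C=C(/Br)C(=O)C(C)C(=O)O
F4 | step 13 | 2-[(3E,11S)-13,13-dibromo-3,11-dimethyl-7-methylidenetrideca-3,12-dien-1-yl]-2-(furan-3-yl)-1,3-dioxolane | C=C(CC/C=C(\C)CCC1(OCCO1)c1ccoc1)CCC[C@H](C)C=C(Br)Br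
F5 | step 13 | methyl (4S,11E)-14-[2-(furan-3-yl)-1,3-dioxolan-2-yl]-4,12-dimethyl-8-methylidenetetradec-11-en-2-ynoate | C=C(CC/C=C(\C)CCC1(OCCO1)c1ccoc1)CCC[C@H](C)C#CC(=O)OC
F6 | step 13 | methyl (2E,4S,11E)-14-[2-(furan-3-yl)-1,3-dioxolan-2-yl]-4,12-dimethyl-8-methylidene-2-(tributylstannyl)tetradeca-2,11-dienoate | C=C(CC/C=C(\C)CCC1(OCCO1)c1ccoc1)CCC[C@H](C)/C=C(/[Sn](CCCC)(CCCC)CCCC)C(=O)OC
F7 | step 13 | methyl (2E,4S,11E)-14-[2-(furan-3-yl)-1,3-dioxolan-2-yl]-2-iodo-4,12-dimethyl-8-methylidenetetradeca-2,11-dienoate | C=C(CC/C=C(\C)CCC1(OCCO1)c1ccoc1)CCC[C@H](C)/C=C(/I)C(=O)OC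
F8 | step 12 | (2S,9E)-12-[2-(furan-3-yl)-1,3-dioxolan-2-yl]-2,10-dimethyl-6-methylidenedodec-9-en-1-ol | C=C(CC/C=C(\C)CCC1(OCCO1)c1ccoc1)CCC[C@H](C)CO
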